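The oxolane ring (O1, C2, C3, C4, C5) is disconnected at C2–C3: C2, bound to O1 and an aryl group, is an acetal carbon, and C3 with its CH2OH arm is an aldehyde enol carbon. Both are held in a seven-membered cyclic vinyl acetal, a 2-aryl-5-(arylmethyl)-4,5-dihydro-1,3-dioxepin. A silyl-triflate-triggered [1,3] O-to-C shift contracts this ring by two atoms, forges C2–C3 and sets C2 and C3 from the single stereocentre C4, while both acetal epimers converge. The precursor comes from an enantioselective benzyl Heck reaction of a 4,7-dihydro-1,3-dioxepin with the complete dihydrobenzofuran arm, itself made by asymmetric carbenoid C–H insertion.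

Key step: step 10

Assumption: the ligand antipode written for the catalyst-controlled step 5 (Rh2(R-PTTL)4) is chosen by analogy with related substrates; if a model run shows the opposite sense, the mirror-image ligand is used and nothing else changes. For the BINOL phosphoramidite in step 9, the sense of induction is to be established in a model run.

Step 1
Reactants: 1 methyl 4-bromo-3,5-dihydroxybenzoate
Product: 2 methyl 4-bromo-3-hydroxy-5-methoxybenzoate
Conditions: MeI (1.0 equiv), K2CO3 (1.0 equiv), DMF, 0 → 23 °C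
Reagents that add atoms: iodomethane, CI
Why: Williamson O-methylation; the two phenols of 1 are equivalent by symmetry, so limiting MeI should give mainly the mono-ether, and recovered 1 is recycled.

Step 2
Reactants: 2 methyl 4-bromo-3-hydroxy-5-methoxybenzoate; 3 [4-(benzyloxy)-3-methoxyphenyl]methanol
Product: 4 methyl 3-{[4-(benzyloxy)-3-methoxyphenyl]methoxy}-4-bromo-5-methoxybenzoate
Conditions: PPh3, DIAD, THF, 0 → 23 °C
Reagents that add atoms: none
Why: Mitsunobu etherification of the acidic ortho-bromophenol with the primary benzylic alcohol, which avoids the unstable electron-rich benzylic halide.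

Step 3
Reactants: 4 methyl 3-{[4-(benzyloxy)-3-methoxyphenyl]methoxy}-4-bromo-5-methoxybenzoate
Product: 5 methyl 3-{[4-(benzyloxy)-3-methoxyphenyl]methoxy}-4-(2-tert-butoxy-2-oxoethyl)-5-methoxybenzoate
Conditions: BrZnCH2CO2tBu (1.5 equiv), Pd(dba)2 (5 mol%), Q-Phos (5 mol%), THF, 50 °C
Reagents that add atoms: (2-tert-butoxy-2-oxoethyl)zinc bromide, CC(C)(C)OC(=O)C[Zn]Br
Why: Negishi-type coupling of a Reformatsky reagent at zerovalent palladium (ester α-arylation); the neutral zinc enolate leaves the methyl ester alone and the bulky ferrocenylphosphine should carry the doubly ortho-substituted bromide.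

Step 4
Reactants: 5 methyl 3-{[4-(benzyloxy)-3-methoxyphenyl]methoxy}-4-(2-tert-butoxy-2-oxoethyl)-5-methoxybenzoate
Product: 6 methyl 3-{[4-(benzyloxy)-3-methoxyphenyl]methoxy}-4-(2-tert-butoxy-1-diazo-2-oxoethyl)-5-methoxybenzoate
Conditions: p-ABSA, DBU, MeCN, 0 → 23 °C
Reagents that add atoms: 4-acetamidobenzenesulfonyl azide, CC(=O)Nc1ccc(cc1)S(=O)(=O)N=[N+]=[N-]
Why: Regitz diazo transfer to the CH2 group activated by the aryl ring and the ester should give the donor/acceptor diazo ester.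

Step 5
Reactants: 6 methyl 3-{[4-(benzyloxy)-3-methoxyphenyl]methoxy}-4-(2-tert-butoxy-1-diazo-2-oxoethyl)-5-methoxybenzoate
Product: 8 3-tert-butyl 6-methyl (2S,3S)-2-[4-(benzyloxy)-3-methoxyphenyl]-4-methoxy-2,3-dihydro-1-benzofuran-3,6-dicarboxylate, via cis-dihydrobenzofuran diester 7 (not isolated)
Conditions: Rh2(R-PTTL)4 (1 mol%), toluene, −60 °C; then NaOMe (0.2 equiv), MeOH, 23 °C
Reagents that add atoms: none
Why: the dirhodium carbenoid undergoes intramolecular 1,5 C–H insertion into the electron-rich benzylic OCH2 group (much faster than into OCH3), the chiral carboxylate ligands setting C2 as S with the cis ester as kinetic product, and methoxide then epimerises only the enolisable C3 to the more stable trans (2S,3S) diester.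

Step 6
Reactants: 8 3-tert-butyl 6-methyl (2S,3S)-2-[4-(benzyloxy)-3-methoxyphenyl]-4-methoxy-2,3-dihydro-1-benzofuran-3,6-dicarboxylate
Product: 9 tert-butyl (2S,3S)-2-[4-(benzyloxy)-3-methoxyphenyl]-6-(hydroxymethyl)-4-methoxy-2,3-dihydro-1-benzofuran-3-carboxylate
Conditions: LiBH4 (2 equiv), THF with MeOH (1 equiv), 0 → 40 °C
Reagents that add atoms: none
Why: chemoselective hydride reduction, in which LiBH4 should reduce the methyl benzoate while the hindered tert-butyl ester stays.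

Step 7
Reactants: 9 tert-butyl (2S,3S)-2-[4-(benzyloxy)-3-methoxyphenyl]-6-(hydroxymethyl)-4-methoxy-2,3-dihydro-1-benzofuran-3-carboxylate
Product: 10 tert-butyl (2S,3S)-2-[4-(benzyloxy)-3-methoxyphenyl]-4-methoxy-6-{[(trifluoroacetyl)oxy]methyl}-2,3-dihydro-1-benzofuran-3-carboxylate
Conditions: (CF3CO)2O, pyridine, CH2Cl2, 0 °C; used crude
Reagents that add atoms: trifluoroacetic anhydride, O=C(OC(=O)C(F)(F)F)C(F)(F)F
Why: O-acylation turns the benzylic alcohol into an ester that ionises readily to a benzylpalladium species.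

Step 8
Reactants: 11 3-(benzyloxy)-4-methoxybenzaldehyde; 12 (Z)-but-2-ene-1,4-diol
Product: 13 2-[3-(benzyloxy)-4-methoxyphenyl]-4,7-dihydro-1,3-dioxepine
Conditions: TsOH·H2O (cat.), toluene, reflux, Dean–Stark trap
Reagents that add atoms: none
Why: acetalisation, in which the cis diol can only close the seven-membered cyclic acetal; 13 is achiral (mirror plane through C2 and the alkene midpoint).

Step 9
Reactants: 10 tert-butyl (2S,3S)-2-[4-(benzyloxy)-3-methoxyphenyl]-4-methoxy-6-{[(trifluoroacetyl)oxy]methyl}-2,3-dihydro-1-benzofuran-3-carboxylate; 13 2-[3-(benzyloxy)-4-methoxyphenyl]-4,7-dihydro-1,3-dioxepine (3 equiv)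
Product: 14 tert-butyl (2S,3S)-2-[4-(benzyloxy)-3-methoxyphenyl]-6-{[(5S)-2-[3-(benzyloxy)-4-methoxyphenyl]-4,5-dihydro-1,3-dioxepin-5-yl]methyl}-4-methoxy-2,3-dihydro-1-benzofuran-3-carboxylate (both epimers at the acetal carbon C2 of the dioxepin)
Conditions: Pd(dba)2 (5 mol%), BINOL-derived phosphoramidite with an N,N-bis(1-phenylethyl)amino group (12 mol%; the diastereomer with both phenylethyl centres opposite in descriptor to the axis, used as whichever enantiomer delivers (5S)-14), iPr2NEt (2 equiv), THF, 50 °C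
Reagents that add atoms: none
Why: asymmetric intermolecular Heck reaction of a benzylic electrophile: oxidative addition of the trifluoroacetate to zerovalent palladium, syn carbopalladation of the cis alkene with ligand control over the two enantiotopic alkene carbons (sets C5 as S), and syn β-hydride elimination, possible only toward the OCH2 group, which gives the enol ether directly; attack on either face gives the same C5 configuration, so only the acetal carbon is a mixture.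

Step 10
Reactants: 14 tert-butyl (2S,3S)-2-[4-(benzyloxy)-3-methoxyphenyl]-6-{[(5S)-2-[3-(benzyloxy)-4-methoxyphenyl]-4,5-dihydro-1,3-dioxepin-5-yl]methyl}-4-methoxy-2,3-dihydro-1-benzofuran-3-carboxylate
Product: 15 tert-butyl (2S,3S)-2-[4-(benzyloxy)-3-methoxyphenyl]-6-{[(3S,4S,5R)-5-[3-(benzyloxy)-4-methoxyphenyl]-4-formyloxolan-3-yl]methyl}-4-methoxy-2,3-dihydro-1-benzofuran-3-carboxylate (on the oxolane: aryl and CHO cis, CHO and arylmethyl trans)
Conditions: TMSOTf (0.2 equiv), CH2Cl2, −78 °C; Et3N quench at −78 °C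
Reagents that add atoms: none
Why: TMSOTf ionises the acetal at the C2–O1 bond (O1, the enol ether oxygen, leaves as a silyl enol ether), giving an aryl-stabilised oxocarbenium ion tethered through O3–C4–C5 to the nucleophilic enol carbon C6, which closes onto C2 in a net [1,3] O-to-C shift that puts O1 and C7 outside the ring as the formyl group and releases the silyl cation again. The closest known reaction type is the Lewis-acid vinyl acetal rearrangement (Petasis–Ferrier-type ring contraction) of 4,5-dihydro-1,3-dioxepins to oxolane-3-carbaldehydes. The oxolane closes in a 5-(enol-exo)-endo-trig mode at the oxocarbenium ion, a closure such cations undergo readily. Oxolane C4 is the untouched C5 of 14; C3 is set because the enol ether is attacked on the face anti to the arylmethyl group in the conformer that minimises 1,3-allylic strain (3,4-trans), and C2 is set by the compact synclinal approach of the E-oxocarbenium ion (2,3-cis), so the C2 aryl and C4 arylmethyl groups end up trans. Because C2 is planar in the ion, both acetal epimers of 14 should converge on 15. The step needs C-attack by the enol ether to outrun Friedel–Crafts capture by the electron-rich benzofuran ring and re-ionisation of the product, which the five-ring tether, the silyl enol ether nucleophile, −78 °C and the cold amine quench should secure.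

Step 11
Reactants: 15 tert-butyl (2S,3S)-2-[4-(benzyloxy)-3-methoxyphenyl]-6-{[(3S,4S,5R)-5-[3-(benzyloxy)-4-methoxyphenyl]-4-formyloxolan-3-yl]methyl}-4-methoxy-2,3-dihydro-1-benzofuran-3-carboxylate
Product: 17 {(2S,3R)-2-[4-(benzyloxy)-3-methoxyphenyl]-6-{[(3S,4S,5R)-5-[3-(benzyloxy)-4-methoxyphenyl]-4-(hydroxymethyl)oxolan-3-yl]methyl}-4-methoxy-2,3-dihydro-1-benzofuran-3-yl}methanol, via C3-epimerised aldehyde 16 (not isolated)
Conditions: DBU (0.3 equiv), THF, 23 °C; then LiAlH4, 0 → 23 °C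
Reagents that add atoms: none
Why: base-mediated enolisation equilibrates the formyl-bearing carbon to the epimer with CHO trans to the neighbouring aryl group and cis to the arylmethyl group, judged the more stable because it removes the aryl/formyl eclipsing interaction, and LiAlH4 then reduces the aldehyde and the tert-butyl ester to the two CH2OH groups while the non-enolisable aryl- and arylmethyl-bearing carbons stay.

Step 12
Reactants: 17 {(2S,3R)-2-[4-(benzyloxy)-3-methoxyphenyl]-6-{[(3S,4S,5R)-5-[3-(benzyloxy)-4-methoxyphenyl]-4-(hydroxymethyl)oxolan-3-yl]methyl}-4-methoxy-2,3-dihydro-1-benzofuran-3-yl}methanol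
Product: 18 CNP0242386.1, (2R,3S,4S)-2-(3-hydroxy-4-methoxyphenyl)-3-(hydroxymethyl)-4-{[(2S,3R)-2-(4-hydroxy-3-methoxyphenyl)-3-(hydroxymethyl)-4-methoxy-2,3-dihydro-1-benzofuran-6-yl]methyl}oxolane
Conditions: H2 (1 atm), Pd/C (10 wt%), EtOAc/MeOH, 23 °C, stopped at full debenzylation
Reagents that add atoms: none
Why: hydrogenolysis of the two aryl benzyl ethers; the cyclic, secondary benzylic C–O bonds of the oxolane and the dihydrobenzofuran should survive under neutral conditions at 1 atm.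

Compound list
1 | methyl 4-bromo-3,5-dihydroxybenzoate | COC(=O)c1cc(O)c(Br)c(O)c1 | starting material
2 | methyl 4-bromo-3-hydroxy-5-methoxybenzoate | COC(=O)c1cc(O)c(Br)c(OC)c1 | intermediate
3 | [4-(benzyloxy)-3-methoxyphenyl]methanol | OCc1ccc(OCc2ccccc2)c(OC)c1 | starting material
4 | methyl 3-{[4-(benzyloxy)-3-methoxyphenyl]methoxy}-4-bromo-5-methoxybenzoate | COC(=O)c1cc(OC)c(Br)c(OCc2ccc(OCc3ccccc3)c(OC)c2)c1 | intermediate
5 | methyl 3-{[4-(benzyloxy)-3-methoxyphenyl]methoxy}-4-(2-tert-butoxy-2-oxoethyl)-5-methoxybenzoate | COC(=O)c1cc(OC)c(CC(=O)OC(C)(C)C)c(OCc2ccc(OCc3ccccc3)c(OC)c2)c1 | intermediate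
6 | methyl 3-{[4-(benzyloxy)-3-methoxyphenyl]methoxy}-4-(2-tert-butoxy-1-diazo-2-oxoethyl)-5-methoxybenzoate | COC(=O)c1cc(OC)c(C(=[N+]=[N-])C(=O)OC(C)(C)C)c(OCc2ccc(OCc3ccccc3)c(OC)c2)c1 | intermediate
7 | 3-tert-butyl 6-methyl (2S,3R)-2-[4-(benzyloxy)-3-methoxyphenyl]-4-methoxy-2,3-dihydro-1-benzofuran-3,6-dicarboxylate (cis, not isolated) | COC(=O)c1cc(OC)c2c(c1)O[C@H](c1ccc(OCc3ccccc3)c(OC)c1)[C@@H]2C(=O)OC(C)(C)C | intermediate
8 | 3-tert-butyl 6-methyl (2S,3S)-2-[4-(benzyloxy)-3-methoxyphenyl]-4-methoxy-2,3-dihydro-1-benzofuran-3,6-dicarboxylate (trans) | COC(=O)c1cc(OC)c2c(c1)O[C@H](c1ccc(OCc3ccccc3)c(OC)c1)[C@H]2C(=O)OC(C)(C)C | intermediate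
9 | tert-butyl (2S,3S)-2-[4-(benzyloxy)-3-methoxyphenyl]-6-(hydroxymethyl)-4-methoxy-2,3-dihydro-1-benzofuran-3-carboxylate | OCc1cc(OC)c2c(c1)O[C@H](c1ccc(OCc3ccccc3)c(OC)c1)[C@H]2C(=O)OC(C)(C)C | intermediate
10 | tert-butyl (2S,3S)-2-[4-(benzyloxy)-3-methoxyphenyl]-4-methoxy-6-{[(trifluoroacetyl)oxy]methyl}-2,3-dihydro-1-benzofuran-3-carboxylate | O=C(OCc1cc(OC)c2c(c1)O[C@H](c1ccc(OCc3ccccc3)c(OC)c1)[C@H]2C(=O)OC(C)(C)C)C(F)(F)F | intermediate
11 | 3-(benzyloxy)-4-methoxybenzaldehyde | COc1ccc(C=O)cc1OCc1ccccc1 | starting material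
12 | (Z)-but-2-ene-1,4-diol | OC/C=C\CO | starting material
13 | 2-[3-(benzyloxy)-4-methoxyphenyl]-4,7-dihydro-1,3-dioxepine | COc1ccc(C2OCC=CCO2)cc1OCc1ccccc1 | intermediate
14 | tert-butyl (2S,3S)-2-[4-(benzyloxy)-3-methoxyphenyl]-6-{[(5S)-2-[3-(benzyloxy)-4-methoxyphenyl]-4,5-dihydro-1,3-dioxepin-5-yl]methyl}-4-methoxy-2,3-dihydro-1-benzofuran-3-carboxylate (both acetal epimers) | COc1ccc(C2OC[C@@H](Cc3cc(OC)c4c(c3)O[C@H](c3ccc(OCc5ccccc5)c(OC)c3)[C@H]4C(=O)OC(C)(C)C)C=CO2)cc1OCc1ccccc1 | intermediate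
15 | tert-butyl (2S,3S)-2-[4-(benzyloxy)-3-methoxyphenyl]-6-{[(3S,4S,5R)-5-[3-(benzyloxy)-4-methoxyphenyl]-4-formyloxolan-3-yl]methyl}-4-methoxy-2,3-dihydro-1-benzofuran-3-carboxylate (aryl/CHO cis) | COc1ccc([C@@H]2OC[C@@H](Cc3cc(OC)c4c(c3)O[C@H](c3ccc(OCc5ccccc5)c(OC)c3)[C@H]4C(=O)OC(C)(C)C)[C@@H]2C=O)cc1OCc1ccccc1 | intermediate
16 | tert-butyl (2S,3S)-2-[4-(benzyloxy)-3-methoxyphenyl]-6-{[(3S,4R,5R)-5-[3-(benzyloxy)-4-methoxyphenyl]-4-formyloxolan-3-yl]methyl}-4-methoxy-2,3-dihydro-1-benzofuran-3-carboxylate (aryl/CHO trans, not isolated) | COc1ccc([C@@H]2OC[C@@H](Cc3cc(OC)c4c(c3)O[C@H](c3ccc(OCc5ccccc5)c(OC)c3)[C@H]4C(=O)OC(C)(C)C)[C@H]2C=O)cc1OCc1ccccc1 | intermediate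
17 | {(2S,3R)-2-[4-(benzyloxy)-3-methoxyphenyl]-6-{[(3S,4S,5R)-5-[3-(benzyloxy)-4-methoxyphenyl]-4-(hydroxymethyl)oxolan-3-yl]methyl}-4-methoxy-2,3-dihydro-1-benzofuran-3-yl}methanol | COc1ccc([C@@H]2OC[C@@H](Cc3cc(OC)c4c(c3)O[C@H](c3ccc(OCc5ccccc5)c(OC)c3)[C@H]4CO)[C@H]2CO)cc1OCc1ccccc1 | intermediate
18 | CNP0242386.1, (2R,3S,4S)-2-(3-hydroxy-4-methoxyphenyl)-3-(hydroxymethyl)-4-{[(2S,3R)-2-(4-hydroxy-3-methoxyphenyl)-3-(hydroxymethyl)-4-methoxy-2,3-dihydro-1-benzofuran-6-yl]methyl}oxolane | COc1ccc([C@@H]2OC[C@@H](Cc3cc(OC)c4c(c3)O[C@H](c3ccc(O)c(OC)c3)[C@H]4CO)[C@H]2CO)cc1O | target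

Total step count: 12. Longest linear sequence: 11 steps (steps 1–7 and 9–12, from 1); step 8 is a one-step side branch.

Steps most likely to fail

Step 9. The ligand may fail to tell the two enantiotopic alkene carbons apart with this large benzyl group, or re-addition of the palladium hydride may move the double bond out of the enol ether position. The fallback sets out from 9 and comes back at 14. Appel bromination (CBr4, PPh3, CH2Cl2, 0 °C) should give the benzylic bromide F1. Hydrostannation of but-2-yne-1,4-diol (Bu3SnH, PdCl2(PPh3)2, THF) gives the vinylstannane diol F2. Stille coupling of F1 with F2 (Pd2(dba)3, AsPh3, NMP, 50 °C) should give the Z-configured 2-(arylmethyl)butenediol F3, and acetalisation of F3 with 11 (PPTS, benzene, reflux) the 4,7-dihydro-1,3-dioxepin F4. Enantioselective double-bond migration with the nickel hydride from NiI2(Me-DuPHOS) of the appropriate hand and LiBHEt3 (THF, −55 → 0 °C), a reaction established for 5-alkyl-4,7-dihydro-1,3-dioxepins, then creates C5 and gives 14.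

Step 10. After ionisation the oxocarbenium ion may be captured by the electron-rich benzofuran ring, the ring may close with poor control of the C2/C4 relationship, or the product may re-ionise at its benzylic ether. The fallback sets out from 14 and comes back at 17 by the lactone aldol route. LiAlH4 (THF, 0 °C) reduces the tert-butyl ester to give the enol acetal alcohol F5, so that no acidic ester remains for the later base step. PPTS in wet acetone hydrolyses the vinyl acetal to the lactol F6. Ag2CO3 on Celite (benzene, reflux) oxidises only the lactol and gives the β-substituted γ-butyrolactone F7. LiHMDS (2.2 equiv, THF, −78 °C) and 11 give the aldol F8, trans to the β-substituent, as a mixture of carbinol epimers. LiAlH4 gives the tetraol F9. CSA (cat., CH2Cl2, 0 °C) ionises the p-methoxybenzylic alcohol, and the primary hydroxyl that can form a five-membered ring closes the oxolane with the aryl group trans to the CH2OH group, whatever the carbinol configuration, which gives 17.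

Step 5. The carbenoid carbon is flanked by two ortho alkoxy groups that twist the aryl ring, so enantiofacial control may be low and insertion into the OCH3 group may compete. The fallback sets out from 2 and comes back at 8 with auxiliary control. O-Allylation (allyl bromide, K2CO3, DMF) gives the allyl ether F10; the coupling of step 3 gives the tert-butyl arylacetate F11, and CF3CO2H in CH2Cl2 the arylacetic acid F12. Pivaloyl chloride/Et3N, then lithiated (S)-4-benzyl-1,3-oxazolidin-2-one (from n-BuLi), gives the imide F13. The Evans syn-aldol reaction (Bu2BOTf, iPr2NEt, CH2Cl2, −78 → 0 °C) with 4-(benzyloxy)-3-methoxybenzaldehyde (COc1cc(C=O)ccc1OCc1ccccc1) sets the carbon next to the imide carbonyl as S in the aldol F14. Pd(PPh3)4 and morpholine remove the allyl group to give the phenol F15. TsOH (cat., CH2Cl2) ionises the p-alkoxybenzylic alcohol and the phenol closes the trans-dihydrobenzofuran imide F16, whatever the carbinol configuration. LiOH/H2O2 (THF/water, 0 °C, Na2SO3 quench) gives the acid F17, and tert-butyl 2,2,2-trichloroacetimidate with BF3·OEt2 (cat.) returns 8.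

Further compounds
F1 | step 9 | tert-butyl (2S,3S)-2-[4-(benzyloxy)-3-methoxyphenyl]-6-(bromomethyl)-4-methoxy-2,3-dihydro-1-benzofuran-3-carboxylate | BrCc1cc(OC)c2c(c1)O[C@H](c1ccc(OCc3ccccc3)c(OC)c1)[C@H]2C(=O)OC(C)(C)C
F2 | step 9 | (2E)-2-(tributylstannyl)but-2-ene-1,4-diol | OC/C=C(\CO)[Sn](CCCC)(CCCC)CCCC
F3 | step 9 | tert-butyl (2S,3S)-2-[4-(benzyloxy)-3-methoxyphenyl]-6-[(2Z)-4-hydroxy-2-(hydroxymethyl)but-2-en-1-yl]-4-methoxy-2,3-dihydro-1-benzofuran-3-carboxylate | OC/C=C(\CO)Cc1cc(OC)c2c(c1)O[C@H](c1ccc(OCc3ccccc3)c(OC)c1)[C@H]2C(=O)OC(C)(C)C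
F4 | step 9 | tert-butyl (2S,3S)-2-[4-(benzyloxy)-3-methoxyphenyl]-6-{[2-[3-(benzyloxy)-4-methoxyphenyl]-4,7-dihydro-1,3-dioxepin-5-yl]methyl}-4-methoxy-2,3-dihydro-1-benzofuran-3-carboxylate | COc1ccc(C2OCC=C(Cc3cc(OC)c4c(c3)O[C@H](c3ccc(OCc5ccccc5)c(OC)c3)[C@H]4C(=O)OC(C)(C)C)CO2)cc1OCc1ccccc1
F5 | step 10 | {(2S,3R)-2-[4-(benzyloxy)-3-methoxyphenyl]-6-{[(5S)-2-[3-(benzyloxy)-4-methoxyphenyl]-4,5-dihydro-1,3-dioxepin-5-yl]methyl}-4-methoxy-2,3-dihydro-1-benzofuran-3-yl}methanol | COc1ccc(C2OC[C@@H](Cc3cc(OC)c4c(c3)O[C@H](c3ccc(OCc5ccccc5)c(OC)c3)[C@H]4CO)C=CO2)cc1OCc1ccccc1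
F6 | step 10 | (4S)-4-{[(2S,3R)-2-[4-(benzyloxy)-3-methoxyphenyl]-3-(hydroxymethyl)-4-methoxy-2,3-dihydro-1-benzofuran-6-yl]methyl}oxolan-2-ol (both anomers) | OC1C[C@H](Cc2cc(OC)c3c(c2)O[C@H](c2ccc(OCc4ccccc4)c(OC)c2)[C@H]3CO)CO1
F7 | step 10 | (4S)-4-{[(2S,3R)-2-[4-(benzyloxy)-3-methoxyphenyl]-3-(hydroxymethyl)-4-methoxy-2,3-dihydro-1-benzofuran-6-yl]methyl}oxolan-2-one | O=C1C[C@H](Cc2cc(OC)c3c(c2)O[C@H](c2ccc(OCc4ccccc4)c(OC)c2)[C@H]3CO)CO1
F8 | step 10 | (3R,4S)-3-{[3-(benzyloxy)-4-methoxyphenyl](hydroxy)methyl}-4-{[(2S,3R)-2-[4-(benzyloxy)-3-methoxyphenyl]-3-(hydroxymethyl)-4-methoxy-2,3-dihydro-1-benzofuran-6-yl]methyl}oxolan-2-one (both carbinol epimers) | O=C1[C@@H](C(O)c2ccc(OC)c(OCc3ccccc3)c2)[C@H](Cc2cc(OC)c3c(c2)O[C@H](c2ccc(OCc4ccccc4)c(OC)c2)[C@H]3CO)CO1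
F9 | step 10 | (2S,3S)-2-{[3-(benzyloxy)-4-methoxyphenyl](hydroxy)methyl}-3-{[(2S,3R)-2-[4-(benzyloxy)-3-methoxyphenyl]-3-(hydroxymethyl)-4-methoxy-2,3-dihydro-1-benzofuran-6-yl]methyl}butane-1,4-diol (both carbinol epimers) | OC[C@@H](Cc1cc(OC)c2c(c1)O[C@H](c1ccc(OCc3ccccc3)c(OC)c1)[C@H]2CO)[C@@H](CO)C(O)c1ccc(OC)c(OCc2ccccc2)c1
F10 | step 5 | methyl 4-bromo-3-methoxy-5-(prop-2-en-1-yloxy)benzoate | COC(=O)c1cc(OC)c(Br)c(OCC=C)c1
F11 | step 5 | methyl 4-(2-tert-butoxy-2-oxoethyl)-3-methoxy-5-(prop-2-en-1-yloxy)benzoate | COC(=O)c1cc(OC)c(CC(=O)OC(C)(C)C)c(OCC=C)c1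
F12 | step 5 | [2-methoxy-4-(methoxycarbonyl)-6-(prop-2-en-1-yloxy)phenyl]acetic acid | COC(=O)c1cc(OC)c(CC(=O)O)c(OCC=C)c1
F13 | step 5 | methyl 4-{2-[(4S)-4-benzyl-2-oxo-1,3-oxazolidin-3-yl]-2-oxoethyl}-3-methoxy-5-(prop-2-en-1-yloxy)benzoate | COC(=O)c1cc(OC)c(CC(=O)N2C(=O)OC[C@@H]2Cc2ccccc2)c(OCC=C)c1
F14 | step 5 | methyl 4-{(2S,3S)-3-[4-(benzyloxy)-3-methoxyphenyl]-1-[(4S)-4-benzyl-2-oxo-1,3-oxazolidin-3-yl]-3-hydroxy-1-oxopropan-2-yl}-3-methoxy-5-(prop-2-en-1-yloxy)benzoate | COC(=O)c1cc(OC)c([C@H](C(=O)N2C(=O)OC[C@@H]2Cc2ccccc2)[C@H](O)c2ccc(OCc3ccccc3)c(OC)c2)c(OCC=C)c1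
F15 | step 5 | methyl 4-{(2S,3S)-3-[4-(benzyloxy)-3-methoxyphenyl]-1-[(4S)-4-benzyl-2-oxo-1,3-oxazolidin-3-yl]-3-hydroxy-1-oxopropan-2-yl}-3-hydroxy-5-methoxybenzoate | COC(=O)c1cc(OC)c([C@H](C(=O)N2C(=O)OC[C@@H]2Cc2ccccc2)[C@H](O)c2ccc(OCc3ccccc3)c(OC)c2)c(O)c1
F16 | step 5 | methyl (2S,3S)-2-[4-(benzyloxy)-3-methoxyphenyl]-3-{[(4S)-4-benzyl-2-oxo-1,3-oxazolidin-3-yl]carbonyl}-4-methoxy-2,3-dihydro-1-benzofuran-6-carboxylate | COC(=O)c1cc(OC)c2c(c1)O[C@H](c1ccc(OCc3ccccc3)c(OC)c1)[C@H]2C(=O)N1C(=O)OC[C@@H]1Cc1ccccc1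
F17 | step 5 | (2S,3S)-2-[4-(benzyloxy)-3-methoxyphenyl]-4-methoxy-6-(methoxycarbonyl)-2,3-dihydro-1-benzofuran-3-carboxylic acid | COC(=O)c1cc(OC)c2c(c1)O[C@H](c1ccc(OCc3ccccc3)c(OC)c1)[C@H]2C(=O)O
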